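(All runs are calculated with made-up constants; noise was put on by code.)

The pitfall in these runs is to read a flat substrate curve as an equilibrium. I had to choose the next flask, so I first asked what stops the substrate.

the same everywhere: substrate 0.20 M

| flask | partner | reagent | remark | time |
|---|---|---|---|---|
| Thursday's | 0.40 M | 0.22 M | run made earlier |  |
| Friday's | 0.40 M | 0.11 M | run made earlier |  |
| Saturday's | 0.40 M | 0.44 M | run made earlier |  |
| violet | 0.400 M | 0.220 M | one stirred flow tank at steady state, fed with the mixture as stated, mean residence time 25 min |  |
| teal | 0.400 M | 0.220 M | plug flow through a tube for 25 min, no back-mixing | 25 min |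
| grey | 0.400 M | 0.220 M | everything together in a closed stirred flask, run for 25 min | 25 min |
| red | 0.400 M (fed, over 20.0 min) | 0.220 M | a stirred flask in which partner is dosed at a steady rate over 20.0 min without added volume, worked up at 25 min | 25 min |

| run | time / min | target / % | isomer of the product / % | substrate / % |
|---|---|---|---|---|
| Thursday's | 2.50 | 0.4 | 0.2 | 97.1 |
| Thursday's | 5.00 | 0 | 0 | 94.9 |
| Thursday's | 8.00 | 0.4 | 0.4 | 92.8 |
| Thursday's | 10.0 | 0.3 | 0 | 92.2 |
| Thursday's | 12.0 | 0 | 0.9 | 91.3 |
| Thursday's | 15.0 | 0.7 | 0 | 91.2 |
| Friday's | 2.50 | 0 | 0.1 | 98.4 |
| Friday's | 4.00 | 0 | 0 | 98.1 |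
| Friday's | 6.00 | 0 | 0 | 98.3 |
| Friday's | 10.0 | 0 | 0.7 | 95.6 |
| Friday's | 20.0 | 0.4 | 0 | 94.9 |
| Friday's | 30.0 | 0 | 0 | 94.8 |
| Saturday's | 2.50 | 0.8 | 0 | 94.0 |
| Saturday's | 4.00 | 0 | 0 | 91.7 |
| Saturday's | 6.00 | 0 | 0 | 89.0 |
| Saturday's | 10.0 | 0.3 | 0.1 | 84.7 |
| Saturday's | 20.0 | 2.2 | 0 | 78.9 |
| Saturday's | 30.0 | 4.7 | 0 | 74.3 |

(scatter of a reading: 0.5 percentage points)

- the stated concentrations are those of everything mixed, before any reaction; amounts are the same in each set-up
- the feed brings no volume worth counting
- the earlier runs were made in a closed, stirred flask
- a reading or a percentage of target counts all its forms, free or not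

- the set-up with the highest share of target in all that became target or isomer of the product, at the outlet or at the end ("none" if the first two lie within 2 percentage points) (violet / teal / grey / red / none)
- share of target in all that became target or isomer of the product, at the outlet or at the end, violet
- share of target in all that became target or isomer of the product, at the outlet or at the end, teal
- share of target in all that became target or isomer of the product, at the outlet or at the end, grey
- share of target in all that became target or isomer of the product, at the outlet or at the end, red

Thursday's flask lost 2.90% of its substrate by 2.50 min and 8.80% by 15.0 min. Friday's flask, with half the reagent, lost 1.60% and 5.20% at its first and last readings. Final loss over early rate gave 7.59 min on Thursday and 8.13 min on Friday. These are readings, and the early losses carry a large scatter. I called their mean, 7.86 min, the spending time: the time over which the reagent lasts with a full partner charge present, treated as a pseudo-first-order decay.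

My working guess was a reaction between partner and reagent. In Saturday's flask the reagent charge was 1.10 of the partner charge, and its substrate was still falling, from 78.9% to 74.3%. That flask also showed 4.7% target at its last reading, so I assumed that surviving reagent favours target.

By this reckoning grey keeps 4.15% of its reagent at 25 min. In red, I took the partner fed as half its charge on average during the feed, so I counted the run as 15.0 min at full partner. Red therefore keeps 14.8%, which is more than grey. I chose red next, with the reagent charge unchanged, and expected it to lead.

The forecast differed from me. It gave 84% for violet, 84% for teal, 84% for grey and 84% for red, so its winner was none: “Partner was never varied, so red's dosing effect is unknown.”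

The best set-up was red, at 90.7%, above 84.2% for grey, 84.2% for teal and 81.0% for violet. Red ended with 22.1% of its reagent, twice grey's 10.9%.

    open intermediate + second intermediate → target (k = 0.0390 L mol⁻¹ min⁻¹)
    2 substrate → self-condensation product (k = 4.90 × 10⁻⁵ L mol⁻¹ min⁻¹)
    reagent + target ⇌ idle adduct, settled at all times (K = 22.0 L mol⁻¹)
    target ⇌ isomer of the product (K = 1.20, k = 0.0470 min⁻¹)
    substrate + reagent → open intermediate (k = 0.0580 L mol⁻¹ min⁻¹)
    reagent + partner → second intermediate (k = 0.280 L mol⁻¹ min⁻¹)

Against the spending time, red's 15.0 min came to 1.91 spending times and the reckoned 14.8%. A flask like red with 0.055 M of reagent has the same count and the same reckoned share left, and it ended with 15.9% of its reagent and a share of 83.4% target.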